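**Plan**
Retrosynthesis: remove the three O-benzyl groups; cut the bond between C6 of the furofuranone and the catechol ring (to enol ether-lactone 12 and boronic acid 13); cut C6–O5 and take out the C6 carbon (to γ-lactone 9); cut the lactone C1–O2 bond and lower C1 to an alkene carbon (to vinyl diol 3); cut C3–C3a (to O-benzylvanillin 1 and vinyl ethylene carbonate 2).
Forward: the chain is joined at C3–C3a by Ir-catalysed (hydroxymethyl)allylation, the lactone ring is made by hydroboration and oxidative lactonisation, the dihydrofuran ring is closed onto a one-carbon unit that becomes C6, the catechol ring is attached at C6, and the phenols are freed.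
Stereochemistry: C3 and C3a are set together by the chiral Ir catalyst (anti, enantioselective); C6 and C6a are both set in the key step by substrate control from C3a and the cis ring fusion.
Enabling feature: C6 is both β to the lactone carbonyl C1 (through C6a) and bound to ring oxygen O5, so the 6,6a-dehydro compound 12 is a cyclic vinylogous carbonate C1(=O)–C6a=C6–O5 in a folded bicycle whose convex face carries H-3a. Because the C6–O5 bond is endocyclic, it cannot align for β-elimination after aryl addition.

Key step: step 7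

Remark: ring positions follow tetrahydro-1H,3H-furo[3,4-c]furan-1-one (C1 carbonyl, O2, C3, C3a, C4, O5, C6, C6a). Catalyst-bound species of catalytic cycles are described in the Why lines and are not numbered.
Assumption: the (S)-ligand of the Ir catalyst is taken to give the (1S,2R)-diol 3; if the sense proves opposite, the (R)-ligand is used and nothing else changes.

Step 1
Reactants: 1 4-(benzyloxy)-3-methoxybenzaldehyde; 2 4-ethenyl-1,3-dioxolan-2-one (vinyl ethylene carbonate, racemic)
Product: 3 (1S,2R)-1-[4-(benzyloxy)-3-methoxyphenyl]-2-ethenylpropane-1,3-diol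
Conditions: [Ir(cod)Cl]2 (2.5 mol %), (S)-SEGPHOS (5 mol %), 4-cyano-3-nitrobenzoic acid (10 mol %), K3PO4 (5 mol %), i-PrOH (2 equiv), THF, 90 °C
Reagents that add atoms: none
Why: Krische-type iridium-catalysed transfer-hydrogenative carbonyl (hydroxymethyl)allylation, in which ionisation and decarboxylation of 2 at the cyclometalated Ir–bisphosphine C,O-benzoate gives an (E)-σ-allyl iridium alkoxide that adds to 1 through a closed chair transition state, so the anti relationship of C1–OH and C2–CH2OH follows from the allyl geometry and the absolute sense at both new centres from the chiral ligand.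

Step 2
Reactants: 3 (1S,2R)-1-[4-(benzyloxy)-3-methoxyphenyl]-2-ethenylpropane-1,3-diol
Product: 4 (1S,2R)-1-[4-(benzyloxy)-3-methoxyphenyl]-2-{[(tert-butyldimethylsilyl)oxy]methyl}but-3-en-1-ol
Conditions: TBSCl (1.05 equiv), imidazole, CH2Cl2, 0 °C
Reagents that add atoms: tert-butyldimethylsilyl chloride, CC(C)(C)[Si](C)(C)Cl
Why: Sterically controlled silylation takes the primary hydroxyl in preference to the hindered secondary benzylic one, which differentiates the future ether oxygen O5 from the future lactone oxygen O2 without touching a stereocentre.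

Step 3
Reactants: 4 (1S,2R)-1-[4-(benzyloxy)-3-methoxyphenyl]-2-{[(tert-butyldimethylsilyl)oxy]methyl}but-3-en-1-ol
Product: 6 (1S,2R)-1-[4-(benzyloxy)-3-methoxyphenyl]-2-{[(tert-butyldimethylsilyl)oxy]methyl}butane-1,4-diol, via B-alkyl-9-BBN adduct 5 (not isolated)
Conditions: 9-BBN (2.5 equiv), THF, 0 °C to rt; then 30% H2O2, aq NaHCO3, 0 °C to rt
Reagents that add atoms: 9-borabicyclo[3.3.1]nonane, B1C2CCCC1CCC2 (its boron stays only in intermediate 5); hydrogen peroxide, OO
Why: Anti-Markovnikov hydroboration of the monosubstituted alkene with bulky 9-BBN and oxidation of the C–B bond (hydroboration–oxidation) should give the primary alcohol, the mild buffered oxidation sparing the silyl ether and leaving both stereocentres untouched.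

Step 4
Reactants: 6 (1S,2R)-1-[4-(benzyloxy)-3-methoxyphenyl]-2-{[(tert-butyldimethylsilyl)oxy]methyl}butane-1,4-diol
Product: 9 (4R,5S)-5-[4-(benzyloxy)-3-methoxyphenyl]-4-{[(tert-butyldimethylsilyl)oxy]methyl}oxolan-2-one, via hydroxy aldehyde 7 (not isolated), via lactol 8 (not isolated)
Conditions: TEMPO (0.2 equiv), PhI(OAc)2 (2.5 equiv), CH2Cl2, rt
Reagents that add atoms: none
Why: TEMPO/PhI(OAc)2 oxidises the primary alcohol faster than the secondary benzylic one, the aldehyde closes to the five-membered lactol with the benzylic hydroxyl and this is oxidised on to the γ-lactone (oxidative lactonisation of a 1,4-diol), the trans C4/C5 relationship being carried over from 3.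

Step 5
Reactants: 9 (4R,5S)-5-[4-(benzyloxy)-3-methoxyphenyl]-4-{[(tert-butyldimethylsilyl)oxy]methyl}oxolan-2-one
Product: 10 (3E,4R,5S)-5-[4-(benzyloxy)-3-methoxyphenyl]-4-{[(tert-butyldimethylsilyl)oxy]methyl}-3-[(dimethylamino)methylidene]oxolan-2-one
Conditions: t-BuOCH(NMe2)2 (2 equiv), PhMe, 100 °C
Reagents that add atoms: tert-butoxybis(dimethylamino)methane (Bredereck's reagent), CN(C)C(OC(C)(C)C)N(C)C
Why: Bredereck aminomethylenation, in which tert-butoxide released from the reagent deprotonates the lactone α-CH2 and the enolate condenses with the formamidinium ion, installs the carbon that becomes C6 at the formyl oxidation level without touching C4 or C5 (the alkene geometry is of no consequence later).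

Step 6
Reactants: 10 (3E,4R,5S)-5-[4-(benzyloxy)-3-methoxyphenyl]-4-{[(tert-butyldimethylsilyl)oxy]methyl}-3-[(dimethylamino)methylidene]oxolan-2-one
Product: 12 (3S,3aR)-3-[4-(benzyloxy)-3-methoxyphenyl]-3a,4-dihydro-1H,3H-furo[3,4-c]furan-1-one, via hydroxy enaminone 11 (not isolated)
Conditions: CSA (1.2 equiv), MeOH, 0 °C to rt; then PPTS (0.2 equiv), PhMe, 4 Å MS, 80 °C
Reagents that add atoms: none
Why: Acid methanolysis frees the primary hydroxyl, C-protonation of the vinylogous carbamate gives an iminium ion that the hydroxyl attacks in a 5-exo-trig closure, and loss of dimethylammonium and of H-6a (amine–alcohol exchange on an enaminone) should leave the conjugated cyclic enol ether, the vinylogous carbamate having kept the lactone carbonyl too unreactive for translactonisation while the hydroxyl is free.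

Step 7
Reactants: 12 (3S,3aR)-3-[4-(benzyloxy)-3-methoxyphenyl]-3a,4-dihydro-1H,3H-furo[3,4-c]furan-1-one; 13 [3,4-bis(benzyloxy)phenyl]boronic acid
Product: 14 (3S,3aR,6S,6aS)-6-[3,4-bis(benzyloxy)phenyl]-3-[4-(benzyloxy)-3-methoxyphenyl]tetrahydro-1H,3H-furo[3,4-c]furan-1-one
Conditions: [Rh(cod)OH]2 (3 mol %), 13 (2 equiv), 1,4-dioxane/H2O 10:1, 60 °C
Reagents that add atoms: none
Why: Proposed new method: transmetalation of 13 to Rh(I)–OH gives aryl–Rh(I), which binds the C6=C6a enol-ether double bond of 12 and inserts with the aryl group going to C6 (β to the lactone carbonyl C1) to form an oxa-π-allyl rhodium enolate that water protonates at C6a, regenerating Rh–OH. The closest known reaction type is the Hayashi–Miyaura Rh(I)-catalysed 1,4-addition of arylboronic acids, established for α,β-unsaturated lactones and for β-oxygenated enones such as chromones but not for a β-alkoxy-α-alkylidene lactone (cyclic vinylogous carbonate). No ring is closed in this step; both rings of the 3,7-dioxabicyclo[3.3.0]octane are already present in 12. C6 is set by substrate control from C3a, the aryl–rhodium adding to the convex face that carries H-3a and lies away from the lactone ring, which places the aryl group exo; C6a is set on protonation by ring strain, since only the cis-fused bicycle is accessible. The step needs 1,4-addition without β-alkoxide elimination: the C6–O5 bond is endocyclic and lies near the nodal plane of the enolate π system, so E1cB ring opening is stereoelectronically slow (the reason flavanones survive the same chemistry), and the neutral aqueous medium should protonate the enolate before it can eliminate. Regiochemistry on the catechol ring is fixed by the position of boron in 13.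

Step 8
Reactants: 14 (3S,3aR,6S,6aS)-6-[3,4-bis(benzyloxy)phenyl]-3-[4-(benzyloxy)-3-methoxyphenyl]tetrahydro-1H,3H-furo[3,4-c]furan-1-one
Product: 15 (3S,3aR,6S,6aS)-6-(3,4-dihydroxyphenyl)-3-(4-hydroxy-3-methoxyphenyl)tetrahydro-1H,3H-furo[3,4-c]furan-1-one (CNP0268159.1)
Conditions: H2 (1 atm), 10% Pd/C, EtOAc, rt, stopped at full O-debenzylation
Reagents that add atoms: none
Why: Hydrogenolysis of the three aryl benzyl ethers over Pd/C is expected to be much faster than cleavage of the ring benzylic C–O bonds at C3 and C6 under neutral conditions at 1 atm, so the reaction is stopped at the triphenol and no stereocentre is affected.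

**Compound list**
1 | 4-(benzyloxy)-3-methoxybenzaldehyde | COc1cc(C=O)ccc1OCc1ccccc1 | starting material
2 | 4-ethenyl-1,3-dioxolan-2-one (racemic) | C=CC1COC(=O)O1 | starting material
3 | (1S,2R)-1-[4-(benzyloxy)-3-methoxyphenyl]-2-ethenylpropane-1,3-diol | COc1cc([C@@H](O)[C@@H](CO)C=C)ccc1OCc1ccccc1 | intermediate
4 | (1S,2R)-1-[4-(benzyloxy)-3-methoxyphenyl]-2-{[(tert-butyldimethylsilyl)oxy]methyl}but-3-en-1-ol | COc1cc([C@@H](O)[C@@H](CO[Si](C)(C)C(C)(C)C)C=C)ccc1OCc1ccccc1 | intermediate
5 | B-alkyl-9-BBN adduct of 4 (boron on the terminal carbon; formed in the flask) | COc1cc([C@@H](O)[C@@H](CO[Si](C)(C)C(C)(C)C)CCB2C3CCCC2CCC3)ccc1OCc1ccccc1 | intermediate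
6 | (1S,2R)-1-[4-(benzyloxy)-3-methoxyphenyl]-2-{[(tert-butyldimethylsilyl)oxy]methyl}butane-1,4-diol | COc1cc([C@@H](O)[C@@H](CO[Si](C)(C)C(C)(C)C)CCO)ccc1OCc1ccccc1 | intermediate
7 | (3R,4S)-4-[4-(benzyloxy)-3-methoxyphenyl]-3-{[(tert-butyldimethylsilyl)oxy]methyl}-4-hydroxybutanal (formed in the flask) | COc1cc([C@@H](O)[C@@H](CO[Si](C)(C)C(C)(C)C)CC=O)ccc1OCc1ccccc1 | intermediate
8 | (4R,5S)-5-[4-(benzyloxy)-3-methoxyphenyl]-4-{[(tert-butyldimethylsilyl)oxy]methyl}oxolan-2-ol (anomeric mixture; formed in the flask) | COc1cc([C@H]2OC(O)C[C@@H]2CO[Si](C)(C)C(C)(C)C)ccc1OCc1ccccc1 | intermediate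
9 | (4R,5S)-5-[4-(benzyloxy)-3-methoxyphenyl]-4-{[(tert-butyldimethylsilyl)oxy]methyl}oxolan-2-one | COc1cc([C@H]2OC(=O)C[C@@H]2CO[Si](C)(C)C(C)(C)C)ccc1OCc1ccccc1 | intermediate
10 | (3E,4R,5S)-5-[4-(benzyloxy)-3-methoxyphenyl]-4-{[(tert-butyldimethylsilyl)oxy]methyl}-3-[(dimethylamino)methylidene]oxolan-2-one | COc1cc([C@H]2OC(=O)/C(=C/N(C)C)[C@@H]2CO[Si](C)(C)C(C)(C)C)ccc1OCc1ccccc1 | intermediate
11 | (3E,4R,5S)-5-[4-(benzyloxy)-3-methoxyphenyl]-3-[(dimethylamino)methylidene]-4-(hydroxymethyl)oxolan-2-one (formed in the flask) | COc1cc([C@H]2OC(=O)/C(=C/N(C)C)[C@@H]2CO)ccc1OCc1ccccc1 | intermediate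
12 | (3S,3aR)-3-[4-(benzyloxy)-3-methoxyphenyl]-3a,4-dihydro-1H,3H-furo[3,4-c]furan-1-one | COc1cc([C@H]2OC(=O)C3=COC[C@@H]32)ccc1OCc1ccccc1 | intermediate
13 | [3,4-bis(benzyloxy)phenyl]boronic acid | OB(O)c1ccc(OCc2ccccc2)c(OCc2ccccc2)c1 | starting material
14 | (3S,3aR,6S,6aS)-6-[3,4-bis(benzyloxy)phenyl]-3-[4-(benzyloxy)-3-methoxyphenyl]tetrahydro-1H,3H-furo[3,4-c]furan-1-one | COc1cc([C@H]2OC(=O)[C@H]3[C@@H]2CO[C@@H]3c2ccc(OCc3ccccc3)c(OCc3ccccc3)c2)ccc1OCc1ccccc1 | intermediate
15 | (3S,3aR,6S,6aS)-6-(3,4-dihydroxyphenyl)-3-(4-hydroxy-3-methoxyphenyl)tetrahydro-1H,3H-furo[3,4-c]furan-1-one | COc1cc([C@H]2OC(=O)[C@H]3[C@@H]2CO[C@@H]3c2ccc(O)c(O)c2)ccc1O | target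

Total steps: 8. Longest linear sequence: 8 steps (1 to 15).

**Steps most likely to fail**

Step 7 (proposed new method). The aryl–rhodium insertion may be too slow on the electron-rich, α-substituted double bond, so that protodeboronation of 13 outruns addition, or the two faces of 12 may not be well discriminated. The fallback uses known oxocarbenium chemistry and sets out from 12. Acid-catalysed addition of methanol across C6=C6a (CSA cat., MeOH, rt) would give the methyl acetal (3S,3aR,6aS)-3-[4-(benzyloxy)-3-methoxyphenyl]-6-methoxytetrahydro-1H,3H-furo[3,4-c]furan-1-one F1 as an anomeric mixture. F1 and commercial 1,2-bis(benzyloxy)benzene with TMSOTf in CH2Cl2 at −40 °C should then undergo Friedel–Crafts C-arylation through the bicyclic oxocarbenium ion, with attack on the convex face and para to a benzyloxy group. This comes back to the route at 14.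

Step 1. Conversion of the electron-rich aldehyde may be incomplete, or enantio- and diastereocontrol may be eroded by reversible dehydrogenation of the benzylic carbinol. The fallback is an auxiliary-controlled Evans syn-aldol route that sets out from 1 and comes back at 9, bypassing steps 1 to 4.
- (S)-4-Benzyloxazolidin-2-one is N-acylated with methyl 4-chloro-4-oxobutanoate (n-BuLi, THF, −78 °C) to the imide (4S)-4-benzyl-3-(4-methoxy-4-oxobutanoyl)-1,3-oxazolidin-2-one F2.
- Its boron enolate (Bu2BOTf, i-Pr2NEt, CH2Cl2, −78 °C) adds to 1 to give the syn-aldol methyl (3S,4S)-3-{[(4S)-4-benzyl-2-oxo-1,3-oxazolidin-3-yl]carbonyl}-4-[4-(benzyloxy)-3-methoxyphenyl]-4-hydroxybutanoate F3.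
- F3 lactonises with CSA to the trans-lactone imide (4S)-4-benzyl-3-{[(2S,3S)-2-[4-(benzyloxy)-3-methoxyphenyl]-5-oxooxolan-3-yl]carbonyl}-1,3-oxazolidin-2-one F4.
- LiOH/H2O2 removes the auxiliary to give (2S,3S)-2-[4-(benzyloxy)-3-methoxyphenyl]-5-oxooxolane-3-carboxylic acid F5.
- BH3·SMe2 reduces the acid in the presence of the lactone to (4R,5S)-5-[4-(benzyloxy)-3-methoxyphenyl]-4-(hydroxymethyl)oxolan-2-one F6, and TBSCl/imidazole then gives 9.

Step 8. Hydrogenolysis may run past O-debenzylation into the benzylic C3–O2 and C6–O5 bonds (over-reduction with ring opening). The fallback sets out from 14 and replaces reduction by Lewis-acid debenzylation with BCl3 and pentamethylbenzene as cation scavenger (CH2Cl2, −78 °C), arriving directly at 15. It makes no new compound (F0).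

Further compounds
F1 | step 7 | (3S,3aR,6aS)-3-[4-(benzyloxy)-3-methoxyphenyl]-6-methoxytetrahydro-1H,3H-furo[3,4-c]furan-1-one (anomeric mixture at C6) | COc1cc([C@H]2OC(=O)[C@H]3[C@@H]2COC3OC)ccc1OCc1ccccc1
F2 | step 1 | (4S)-4-benzyl-3-(4-methoxy-4-oxobutanoyl)-1,3-oxazolidin-2-one | COC(=O)CCC(=O)N1[C@@H](Cc2ccccc2)COC1=O
F3 | step 1 | methyl (3S,4S)-3-{[(4S)-4-benzyl-2-oxo-1,3-oxazolidin-3-yl]carbonyl}-4-[4-(benzyloxy)-3-methoxyphenyl]-4-hydroxybutanoate | COc1cc([C@@H](O)[C@H](CC(=O)OC)C(=O)N2[C@@H](Cc3ccccc3)COC2=O)ccc1OCc1ccccc1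
F4 | step 1 | (4S)-4-benzyl-3-{[(2S,3S)-2-[4-(benzyloxy)-3-methoxyphenyl]-5-oxooxolan-3-yl]carbonyl}-1,3-oxazolidin-2-one | COc1cc([C@H]2OC(=O)C[C@@H]2C(=O)N2[C@@H](Cc3ccccc3)COC2=O)ccc1OCc1ccccc1
F5 | step 1 | (2S,3S)-2-[4-(benzyloxy)-3-methoxyphenyl]-5-oxooxolane-3-carboxylic acid | COc1cc([C@H]2OC(=O)C[C@@H]2C(=O)O)ccc1OCc1ccccc1
F6 | step 1 | (4R,5S)-5-[4-(benzyloxy)-3-methoxyphenyl]-4-(hydroxymethyl)oxolan-2-one | COc1cc([C@H]2OC(=O)C[C@@H]2CO)ccc1OCc1ccccc1
F0 | step 8 | none | none
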